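**Strategy.** The cyclohexanone ring is numbered C1 (ketone), C2 and C3 (epoxide), C4, C5 (side chain) and C6 (ester carbinol); C7 and C8 are the methylidene and acetoxy carbons of the side chain. The C1(=O)–C6(O) α-ketol unit joins two carbons of like, acceptor polarity, so the ring is disconnected there to a (Z)-configured 1,6-enedial that already carries the complete acetoxy side chain. A thiazolium-carbene-catalysed intramolecular benzoin reaction reverses the polarity of C1, closes the six-membered ring and sets C6 trans to C5 in one operation. C5 comes from an Evans alkylation, C8 from an asymmetric Nozaki–Hiyama–Kishi coupling; esterification and a hydroxyl-directed epoxidation complete the target.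

Key step: step 11

Remark on the chemistry: compounds 2 and 5 and the thiazolium salt of step 11 are taken as purchasable. In step 8 the ligand enantiomer is the one that leads to the 5R carbinol, which has to be assigned on the product.

Step 1
Reactants: 1 (tert-butyldimethylsilyloxy)acetaldehyde; 2 ethyl 2-[bis(2,2,2-trifluoroethoxy)phosphoryl]propanoate
Product: 3 ethyl (2Z)-4-[(tert-butyldimethylsilyl)oxy]-2-methylbut-2-enoate
Conditions: KN(SiMe3)2, 18-crown-6, THF, −78 °C
Reagents that add atoms: none
Why: Still–Gennari olefination, in which the electron-poor phosphonate under dissociating conditions should give the (Z)-trisubstituted enoate, with the ester carbon (later C1) cis to the CH2O carbon (later C4).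

Step 2
Reactants: 3 ethyl (2Z)-4-[(tert-butyldimethylsilyl)oxy]-2-methylbut-2-enoate
Product: 4 ethyl (2Z)-4-bromo-2-methylbut-2-enoate
Conditions: Ph3PBr2, CH2Cl2, 0 °C to rt
Reagents that add atoms: dibromotriphenylphosphorane BrP(Br)(c1ccccc1)(c1ccccc1)c1ccccc1
Why: direct conversion of a silyl ether into a bromide (oxyphosphonium formation, then SN2 by bromide), which avoids the free (Z)-γ-hydroxy ester that would lactonize and should leave the Z geometry untouched.

Step 3
Reactants: 5 3-bromobut-3-enoic acid; 6 (4S)-4-benzyl-1,3-oxazolidin-2-one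
Product: 8 (4S)-4-benzyl-3-(3-bromobut-3-enoyl)-1,3-oxazolidin-2-one, via mixed pivalic anhydride 7 (not isolated)
Conditions: t-BuCOCl, Et3N, THF, −20 °C; then 6, LiCl, rt
Reagents that add atoms: pivaloyl chloride CC(C)(C)C(Cl)=O (its atoms stay in 7 only, not in 8)
Why: standard N-acylation of the Evans auxiliary through the mixed anhydride, the hindered pivaloyl carbonyl directing attack to the desired acyl group.

Step 4
Reactants: 8 (4S)-4-benzyl-3-(3-bromobut-3-enoyl)-1,3-oxazolidin-2-one; 4 ethyl (2Z)-4-bromo-2-methylbut-2-enoate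
Product: 9 ethyl (2Z,5R)-5-{[(4S)-4-benzyl-2-oxo-1,3-oxazolidin-3-yl]carbonyl}-6-bromo-2-methylhepta-2,6-dienoate
Conditions: NaN(SiMe3)2, THF, −78 °C; then 4, −78 to −45 °C
Reagents that add atoms: none
Why: Evans asymmetric alkylation, in which the chelated sodium (Z)-enolate is alkylated by the allylic bromide (SN2) on the face opposite the benzyl group and so sets C5 (5R here), the low temperature keeping the β-bromovinyl enolate from eliminating bromide.

Step 5
Reactants: 9 ethyl (2Z,5R)-5-{[(4S)-4-benzyl-2-oxo-1,3-oxazolidin-3-yl]carbonyl}-6-bromo-2-methylhepta-2,6-dienoate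
Product: 10 (2Z,5R)-5-(1-bromoethenyl)-2-methylhex-2-ene-1,6-diol
Conditions: LiAlH4, THF, −10 to 0 °C
Reagents that add atoms: none
Why: hydride reduction of the imide (releasing the auxiliary) and 1,2-reduction of the enoate should give both primary alcohols, while the vinyl bromide, the Z alkene and C5 are not affected at this temperature.

Step 6
Reactants: 10 (2Z,5R)-5-(1-bromoethenyl)-2-methylhex-2-ene-1,6-diol
Product: 11 (2Z,5R)-5-(1-bromoethenyl)-2-methyl-1,6-bis[(triethylsilyl)oxy]hex-2-ene
Conditions: Et3SiCl, imidazole, CH2Cl2, 0 °C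
Reagents that add atoms: chlorotriethylsilane CC[Si](Cl)(CC)CC
Why: routine silylation, triethylsilyl being chosen because primary triethylsilyl ethers can later be oxidized directly to aldehydes.

Step 7
Reactants: 12 4-methylpent-3-en-1-ol
Product: 13 4-methylpent-3-enal
Conditions: Dess–Martin periodinane, NaHCO3, CH2Cl2, 0 °C to rt; used at once as a solution
Reagents that add atoms: none
Why: buffered Dess–Martin oxidation should give the β,γ-unsaturated aldehyde without migration of the double bond into conjugation.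

Step 8
Reactants: 11 (2Z,5R)-5-(1-bromoethenyl)-2-methyl-1,6-bis[(triethylsilyl)oxy]hex-2-ene; 13 4-methylpent-3-enal
Product: 14 (5R,7S,9Z)-2,10-dimethyl-6-methylidene-11-[(triethylsilyl)oxy]-7-{[(triethylsilyl)oxy]methyl}undeca-2,9-dien-5-ol
Conditions: CrCl2, NiCl2 (cat.), chiral oxazoline–sulfonamide ligand N-[2-(4-isopropyl-4,5-dihydro-1,3-oxazol-2-yl)-6-methylphenyl]methanesulfonamide, Et3N, THF, rt
Reagents that add atoms: none
Why: Nozaki–Hiyama–Kishi coupling, in which the alkenylchromium formed from the 2-bromoalkene under nickel catalysis adds chemoselectively to the aldehyde and the chiral ligand on chromium (reagent control) should set the carbinol C8 as R (5R in this name).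

Step 9
Reactants: 14 (5R,7S,9Z)-2,10-dimethyl-6-methylidene-11-[(triethylsilyl)oxy]-7-{[(triethylsilyl)oxy]methyl}undeca-2,9-dien-5-ol
Product: 15 (5R,7S,9Z)-2,10-dimethyl-6-methylidene-11-[(triethylsilyl)oxy]-7-{[(triethylsilyl)oxy]methyl}undeca-2,9-dien-5-yl acetate
Conditions: Ac2O, pyridine, DMAP (cat.), CH2Cl2, 0 °C to rt
Reagents that add atoms: acetic anhydride CC(=O)OC(C)=O
Why: routine acetylation of the only free hydroxyl, with retention at C8.

Step 10
Reactants: 15 (5R,7S,9Z)-2,10-dimethyl-6-methylidene-11-[(triethylsilyl)oxy]-7-{[(triethylsilyl)oxy]methyl}undeca-2,9-dien-5-yl acetate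
Product: 16 (3R)-6-methyl-2-[(2S,4Z)-5-methyl-1,6-dioxohex-4-en-2-yl]hepta-1,5-dien-3-yl acetate
Conditions: (COCl)2, DMSO, CH2Cl2, −78 to −35 °C; then i-Pr2NEt, −78 to 0 °C; used at once
Reagents that add atoms: none
Why: Swern conditions cleave and oxidize primary triethylsilyl ethers directly, so both ends should become aldehydes in one operation, the hindered amine and cold quench protecting the Z-enal and the C5 centre.

Step 11
Reactants: 16 (3R)-6-methyl-2-[(2S,4Z)-5-methyl-1,6-dioxohex-4-en-2-yl]hepta-1,5-dien-3-yl acetate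
Product: 17 (3R)-2-[(1S,2S)-2-hydroxy-4-methyl-3-oxocyclohex-4-en-1-yl]-6-methylhepta-1,5-dien-3-yl acetate
Conditions: 3-benzyl-5-(2-hydroxyethyl)-4-methylthiazolium chloride (cat.), i-Pr2NEt (cat.), degassed 1,4-dioxane, high dilution, 40 °C
Reagents that add atoms: none
Why: The thiazol-2-ylidene adds to the conjugated C1 aldehyde of 16, proton transfer gives the Breslow intermediate in which C1 is a nucleophilic acyl-anion equivalent, this carbon attacks the C6 aldehyde, and collapse of the adduct releases the carbene and the α-hydroxy ketone. The closest known reaction type is the thiazolium-catalysed intramolecular benzoin (acyloin) cyclization of 1,6-dialdehydes to 2-hydroxycyclohexanones. The six-membered carbocycle closes in the 6-exo-trig mode by attack on the C6 carbonyl. The new stereocentre C6 is controlled by C5: in the chair-like closure the C5 side chain and the C6 oxygen are both pseudo-equatorial, and because C6 stays epimerizable through the ene-diol under the conditions, the trans (5S,6S) ketol should also be the thermodynamic product. The step needs acyl-anion formation at C1 and not at C6 or C3, and an intact C5 centre: the α-branched C6 aldehyde is a poor donor, the regioisomeric ketol would drain by retro-benzoin and ene-diol equilibration into the conjugated enone 17, attack through C3 would need a four-membered ring, thiazolium carbenes favour acyl-anion over homoenolate reactivity of enals, and the weak amine base in catalytic amount limits enolization at C5.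

Step 12
Reactants: 17 (3R)-2-[(1S,2S)-2-hydroxy-4-methyl-3-oxocyclohex-4-en-1-yl]-6-methylhepta-1,5-dien-3-yl acetate; 18 3-methylbut-2-enoic acid
Product: 19 (1S,6S)-6-[(3R)-3-acetoxy-6-methylhepta-1,5-dien-2-yl]-3-methyl-2-oxocyclohex-3-en-1-yl 3-methylbut-2-enoate
Conditions: DCC, DMAP (cat.), CH2Cl2, 0 °C to rt
Reagents that add atoms: none
Why: Steglich esterification of the α-ketol hydroxyl, the carbodiimide activation avoiding ketene formation and deconjugation of the senecioyl unit, with retention at C6.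

Step 13
Reactants: 19 (1S,6S)-6-[(3R)-3-acetoxy-6-methylhepta-1,5-dien-2-yl]-3-methyl-2-oxocyclohex-3-en-1-yl 3-methylbut-2-enoate
Product: 20 (1S,2S,6S)-6-[(3R)-3-acetoxy-6-methylhepta-1,5-dien-2-yl]-2-hydroxy-3-methylcyclohex-3-en-1-yl 3-methylbut-2-enoate
Conditions: NaBH4, CeCl3·7H2O, MeOH, −78 °C
Reagents that add atoms: none
Why: Luche 1,2-reduction, in which axial hydride attack on the half-chair with the C5 and C6 substituents pseudo-equatorial should give the pseudo-equatorial C1 alcohol, cis to the C5 side chain and trans to the C6 ester (as carvone gives cis-carveol), both esters surviving.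

Step 14
Reactants: 20 (1S,2S,6S)-6-[(3R)-3-acetoxy-6-methylhepta-1,5-dien-2-yl]-2-hydroxy-3-methylcyclohex-3-en-1-yl 3-methylbut-2-enoate
Product: 21 (1R,2R,3S,4S,6S)-4-[(3R)-3-acetoxy-6-methylhepta-1,5-dien-2-yl]-2-hydroxy-1-methyl-7-oxabicyclo[4.1.0]heptan-3-yl 3-methylbut-2-enoate
Conditions: VO(acac)2 (cat.), t-BuOOH, CH2Cl2, 0 °C to rt
Reagents that add atoms: tert-butyl hydroperoxide CC(C)(C)OO
Why: vanadium-catalysed hydroxyl-directed epoxidation delivers oxygen to the C2=C3 bond on the face of the C1 hydroxyl, so the epoxide should form cis to the C5 side chain and trans to the C6 ester, while the other alkenes (no free allylic hydroxyl, or electron-poor) are left alone.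

Step 15
Reactants: 21 (1R,2R,3S,4S,6S)-4-[(3R)-3-acetoxy-6-methylhepta-1,5-dien-2-yl]-2-hydroxy-1-methyl-7-oxabicyclo[4.1.0]heptan-3-yl 3-methylbut-2-enoate
Product: 22 (1S,3S,4S,6S)-4-[(3R)-3-acetoxy-6-methylhepta-1,5-dien-2-yl]-1-methyl-2-oxo-7-oxabicyclo[4.1.0]heptan-3-yl 3-methylbut-2-enoate
Conditions: Dess–Martin periodinane, NaHCO3, CH2Cl2, 0 °C to rt
Reagents that add atoms: none
Why: buffered Dess–Martin oxidation of the epoxy alcohol should give the epoxy ketone without opening the epoxide or epimerizing C6.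

**Compound list**

1 | (tert-butyldimethylsilyloxy)acetaldehyde | O=CCO[Si](C)(C)C(C)(C)C | starting material
2 | ethyl 2-[bis(2,2,2-trifluoroethoxy)phosphoryl]propanoate | CCOC(=O)C(C)P(=O)(OCC(F)(F)F)OCC(F)(F)F | starting material
3 | ethyl (2Z)-4-[(tert-butyldimethylsilyl)oxy]-2-methylbut-2-enoate | CCOC(=O)/C(C)=C\CO[Si](C)(C)C(C)(C)C | intermediate
4 | ethyl (2Z)-4-bromo-2-methylbut-2-enoate | CCOC(=O)/C(C)=C\CBr | intermediate
5 | 3-bromobut-3-enoic acid | OC(=O)CC(Br)=C | starting material
6 | (4S)-4-benzyl-1,3-oxazolidin-2-one | O=C1OC[C@H](Cc2ccccc2)N1 | starting material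
7 | 3-bromobut-3-enoic pivalic anhydride (mixed anhydride) | CC(C)(C)C(=O)OC(=O)CC(Br)=C | intermediate
8 | (4S)-4-benzyl-3-(3-bromobut-3-enoyl)-1,3-oxazolidin-2-one | O=C1OC[C@H](Cc2ccccc2)N1C(=O)CC(Br)=C | intermediate
9 | ethyl (2Z,5R)-5-{[(4S)-4-benzyl-2-oxo-1,3-oxazolidin-3-yl]carbonyl}-6-bromo-2-methylhepta-2,6-dienoate | O=C1OC[C@H](Cc2ccccc2)N1C(=O)[C@@H](C/C=C(C)\C(=O)OCC)C(Br)=C | intermediate
10 | (2Z,5R)-5-(1-bromoethenyl)-2-methylhex-2-ene-1,6-diol | OC/C(C)=C\C[C@H](CO)C(Br)=C | intermediate
11 | (2Z,5R)-5-(1-bromoethenyl)-2-methyl-1,6-bis[(triethylsilyl)oxy]hex-2-ene | CC[Si](CC)(CC)OC/C(C)=C\C[C@H](CO[Si](CC)(CC)CC)C(Br)=C | intermediate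
12 | 4-methylpent-3-en-1-ol | CC(C)=CCCO | starting material
13 | 4-methylpent-3-enal | CC(C)=CCC=O | intermediate
14 | (5R,7S,9Z)-2,10-dimethyl-6-methylidene-11-[(triethylsilyl)oxy]-7-{[(triethylsilyl)oxy]methyl}undeca-2,9-dien-5-ol | CC[Si](CC)(CC)OC/C(C)=C\C[C@H](CO[Si](CC)(CC)CC)C(=C)[C@H](O)CC=C(C)C | intermediate
15 | (5R,7S,9Z)-2,10-dimethyl-6-methylidene-11-[(triethylsilyl)oxy]-7-{[(triethylsilyl)oxy]methyl}undeca-2,9-dien-5-yl acetate | CC[Si](CC)(CC)OC/C(C)=C\C[C@H](CO[Si](CC)(CC)CC)C(=C)[C@H](OC(C)=O)CC=C(C)C | intermediate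
16 | (3R)-6-methyl-2-[(2S,4Z)-5-methyl-1,6-dioxohex-4-en-2-yl]hepta-1,5-dien-3-yl acetate | O=C/C(C)=C\C[C@H](C=O)C(=C)[C@H](OC(C)=O)CC=C(C)C | intermediate
17 | (3R)-2-[(1S,2S)-2-hydroxy-4-methyl-3-oxocyclohex-4-en-1-yl]-6-methylhepta-1,5-dien-3-yl acetate | CC1=CC[C@@H](C(=C)[C@H](OC(C)=O)CC=C(C)C)[C@H](O)C1=O | intermediate
18 | 3-methylbut-2-enoic acid | CC(C)=CC(=O)O | starting material
19 | (1S,6S)-6-[(3R)-3-acetoxy-6-methylhepta-1,5-dien-2-yl]-3-methyl-2-oxocyclohex-3-en-1-yl 3-methylbut-2-enoate | CC1=CC[C@@H](C(=C)[C@H](OC(C)=O)CC=C(C)C)[C@H](OC(=O)C=C(C)C)C1=O | intermediate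
20 | (1S,2S,6S)-6-[(3R)-3-acetoxy-6-methylhepta-1,5-dien-2-yl]-2-hydroxy-3-methylcyclohex-3-en-1-yl 3-methylbut-2-enoate | CC1=CC[C@@H](C(=C)[C@H](OC(C)=O)CC=C(C)C)[C@H](OC(=O)C=C(C)C)[C@H]1O | intermediate
21 | (1R,2R,3S,4S,6S)-4-[(3R)-3-acetoxy-6-methylhepta-1,5-dien-2-yl]-2-hydroxy-1-methyl-7-oxabicyclo[4.1.0]heptan-3-yl 3-methylbut-2-enoate | C=C([C@@H](CC=C(C)C)OC(C)=O)[C@@H]1C[C@@H]2O[C@]2(C)[C@H](O)[C@H]1OC(=O)C=C(C)C | intermediate
22 | (1S,3S,4S,6S)-4-[(3R)-3-acetoxy-6-methylhepta-1,5-dien-2-yl]-1-methyl-2-oxo-7-oxabicyclo[4.1.0]heptan-3-yl 3-methylbut-2-enoate | C=C([C@@H](CC=C(C)C)OC(C)=O)[C@@H]1C[C@@H]2O[C@]2(C)C(=O)[C@H]1OC(=O)C=C(C)C | target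

**Step count.** Total: 15 steps. Longest linear sequence: 13 steps (steps 1, 2, 4, 5, 6, 8, 9, 10, 11, 12, 13, 14, 15); steps 3 and 7 prepare the branch fragments 8 and 13.

**Steps most likely to fail, and fallbacks**

Step 11 (key step). What may go wrong: the amine base may enolize the α-branched, β,γ-unsaturated C6 aldehyde before ring closure, which erodes the configuration at C5. The enal–carbene adduct may also be diverted into homoenolate or enolate pathways instead of acyl-anion addition. The fallback replaces base-mediated polarity reversal by a neutral, reductive union of the two carbonyl carbons. It sets out from 16: SmI2 in THF at −78 °C under slow addition should couple the two aldehydes through ketyl radicals to the cis-diol (3R)-2-[(1S,2S,3R)-2,3-dihydroxy-4-methylcyclohex-4-en-1-yl]-6-methylhepta-1,5-dien-3-yl acetate F1, with the C6 oxygen anti to the C5 substituent and the C1 configuration immaterial. Selective oxidation of the allylic C1 carbinol with MnO2 in CH2Cl2 then returns to the route at 17.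

Step 4. What may go wrong: the sodium enolate may eliminate bromide from the β-bromovinyl group to give an allenyl imide, the product may be deprotonated by unreacted enolate, or the enolate may add in conjugate fashion to the γ-bromo enoate. The fallback avoids this enolate altogether and builds C8 first. It sets out from 8, 13 and 4. A Nozaki–Hiyama–Kishi coupling of 8 with 13 (CrCl2, NiCl2 cat., the enantiomeric ligand) should give the 8S alkoxide, which closes onto the imide carbonyl, expels the auxiliary and gives (5S)-4-methylidene-5-(3-methylbut-2-en-1-yl)oxolan-2-one F4. Its lithium enolate (LiN(i-Pr)2, THF, −78 °C) should be alkylated by 4 anti to the ring substituent to give ethyl (2Z)-2-methyl-4-[(3S,5S)-4-methylidene-5-(3-methylbut-2-en-1-yl)-2-oxooxolan-3-yl]but-2-enoate F5. LiAlH4 reduces lactone and ester to (5S,7S,9Z)-7-(hydroxymethyl)-2,10-dimethyl-6-methylideneundeca-2,9-diene-5,11-diol F6. Et3SiCl (2 equiv) and imidazole silylate the two primary hydroxyls to (5S,7S,9Z)-2,10-dimethyl-6-methylidene-11-[(triethylsilyl)oxy]-7-{[(triethylsilyl)oxy]methyl}undeca-2,9-dien-5-ol F7, the C8 epimer of 14. A Mitsunobu reaction with acetic acid (PPh3, DIAD) installs the acetate with inversion at C8 and returns to the route at 15.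

Step 8. What may go wrong: oxidative addition of the hindered 2-bromoalkene to nickel may be slow, the chiral ligand may give weak facial control at the new carbinol because the remote C5 centre gives no help, and aldehyde 13 may isomerize into conjugation during a slow coupling. The fallback separates C–C bond formation from stereocontrol. It sets out from 11: bromine–lithium exchange (t-BuLi, Et2O, −78 °C) and addition of 13 should give 14 mixed with its C8 epimer (5S,7S,9Z)-2,10-dimethyl-6-methylidene-11-[(triethylsilyl)oxy]-7-{[(triethylsilyl)oxy]methyl}undeca-2,9-dien-5-ol F2. Dess–Martin oxidation of the mixture gives (7S,9Z)-2,10-dimethyl-6-methylidene-11-[(triethylsilyl)oxy]-7-{[(triethylsilyl)oxy]methyl}undeca-2,9-dien-5-one F3. Corey–Bakshi–Shibata reduction with (S)-2-methyl-CBS-oxazaborolidine and catecholborane (toluene, −78 °C), the 1,1-disubstituted alkenyl group acting as the large substituent, should set the carbinol as 5R and return to the route at 14.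

**Further compounds**

F1 | step 11 | (3R)-2-[(1S,2S,3R)-2,3-dihydroxy-4-methylcyclohex-4-en-1-yl]-6-methylhepta-1,5-dien-3-yl acetate | CC1=CC[C@@H](C(=C)[C@H](OC(C)=O)CC=C(C)C)[C@H](O)[C@@H]1O
F2 | step 8 | (5S,7S,9Z)-2,10-dimethyl-6-methylidene-11-[(triethylsilyl)oxy]-7-{[(triethylsilyl)oxy]methyl}undeca-2,9-dien-5-ol | CC[Si](CC)(CC)OC/C(C)=C\C[C@H](CO[Si](CC)(CC)CC)C(=C)[C@@H](O)CC=C(C)C
F3 | step 8 | (7S,9Z)-2,10-dimethyl-6-methylidene-11-[(triethylsilyl)oxy]-7-{[(triethylsilyl)oxy]methyl}undeca-2,9-dien-5-one | CC[Si](CC)(CC)OC/C(C)=C\C[C@H](CO[Si](CC)(CC)CC)C(=C)C(=O)CC=C(C)C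
F4 | step 4 | (5S)-4-methylidene-5-(3-methylbut-2-en-1-yl)oxolan-2-one | O=C1CC(=C)[C@H](CC=C(C)C)O1
F5 | step 4 | ethyl (2Z)-2-methyl-4-[(3S,5S)-4-methylidene-5-(3-methylbut-2-en-1-yl)-2-oxooxolan-3-yl]but-2-enoate | CCOC(=O)/C(C)=C\C[C@@H]1C(=O)O[C@@H](CC=C(C)C)C1=C
F6 | step 4 | (5S,7S,9Z)-7-(hydroxymethyl)-2,10-dimethyl-6-methylideneundeca-2,9-diene-5,11-diol | OC/C(C)=C\C[C@H](CO)C(=C)[C@@H](O)CC=C(C)C
F7 | step 4 | (5S,7S,9Z)-2,10-dimethyl-6-methylidene-11-[(triethylsilyl)oxy]-7-{[(triethylsilyl)oxy]methyl}undeca-2,9-dien-5-ol (same compound as F2) | CC[Si](CC)(CC)OC/C(C)=C\C[C@H](CO[Si](CC)(CC)CC)C(=C)[C@@H](O)CC=C(C)C
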